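(The constants used here come from no measurement; the flask was simulated.)

1. Cedar runs at 1.52: this is its drain number, how many times over the side step would empty the reversible pool of substrate, target and isomer of the product during the run at its starting pace.

| flask | substrate | reagent | catalyst | time |
|---|---|---|---|---|
| cedar | 20 mM | 25.0 mM | 20 µM | 2.0 h |
| ash | 20 mM | 40.0 mM | 20 µM | 2.0 h |
| maple | 20 mM | 60.0 mM | 20 µM | 2.0 h |
| oak | 20 mM | 100 mM | 20 µM | 2.0 h |

    substrate + reagent ⇌ target (K1 = 22 /M, k1 = 6.2 /M/min)
    substrate + target → side product (k2 = 6.0 /M/min)
    substrate + reagent ⇌ isomer of the product (K3 = 67 /M, k3 = 0.31 /M/min)
    target + catalyst ⇌ isomer of the product + catalyst, rate k4*[catalyst]*[target] forward; the back reaction follows from the equilibrium constant (k4 = 3100 /M/min)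

- a species is counted by the substrate in it: one side product counts as two
- "hardly changes" means that all values lie within two and a half points (for a concentration: within two and a half percent of the largest)
- run time (cedar): 2.0 h

* share of target in all that became target or isomer of the product or side product for cedar, ash, maple, oak, in this order
* how the row runs (rises all the way / rises, then falls / hardly changes / falls all the way / falls, then rises)

2. My reckoning, with reagent held at its charge: in cedar the step to target relaxes in about 1.59 min, and the catalyst joins target and isomer in about 8.42 min, both far shorter than 2.0 h. So cedar's pool is a pre-equilibrium: each substrate stands beside 0.55 target and 1.7 isomer, a pool factor of 3.23.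

3. The drain number is 2 (substrate units per side product) times the side-step constant, the target balance K1 × reagent, the substrate charge and the time, divided by the pool factor squared. The pool falls second-order, so the fraction left is 1/(1 + drain number). From cedar to oak the number runs 1.52, 1.22, 0.946, 0.646.

4. Target over everything no longer substrate then gives 7.71 %, 9.65 %, 11.6 %, 14.4 %: a rising row.

5. One number is not enough: the reckoned outcome for cedar uses 11.5 mM of the 25.0 mM reagent that was held at its charge, and the isomer starts from nothing while the drain already runs. My row should stand high, though still rising.

6. The forecast, lower than my row, gives 4.2 %, 5.8 %, 7.4 %, 9.8 %, rises all the way: “More reagent pushes free substrate down and holds more material as target”.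

7. The flasks give 5.01 %, 6.48 %, 8.04 %, 10.4 %: rises all the way, and the forecast stands within its margin.

At 2.00 h cedar's step to target relaxes with a half-life of 1.79 min, far shorter than the run, while substrate's half-life through the side step is 2.2 h, close to the run time. At 2.00 h cedar makes target at 0.770 of the rate at which it uses it up, each step taken net. Its drain number of 1.52 exceeds oak's 0.646, and the fractions run the same way: outside side product stand 33.9 % in cedar against 39.7 % reckoned, and 48.4 % in oak against 60.8 %.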